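**Synthesis plan**

1. Numbering and target: the pyrrole is N-4, C-3, C-2, C-1, C-9a. The azepane is N-4, C-5 to C-9, C-9a. The carbocycle is C-1, C-9a, C-9, C-10 (ethyl), C-11 (O), C-12. The ring lactone adds C-13 (CH–CH3), and the side lactone runs from C-18 (O–CH on C-3) to C-20 (CH–CH3). The target is 9R,10R,11R,12S,13S,18R,20S.
2. Cuts, in order: the C–H bonds at C-12/C-13 and C-6/C-7; then C-6=C-7 (metathesis); then C-9a–C-1 and C-3–C-2 together (münchnone plus alkyne). Next come the bonds around C-9a, N-4 and C-3 (Ugi reaction), and last C-9–C-8 (α-allylation) and C-10–C-11 (vinylogous Michael addition).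
3. Enabling feature: the pyrrole ring N-4/C-3/C-2/C-1/C-9a is the hub of the tetracycle. Its N-4–C-9a edge belongs to the seven-membered ring, its C-1–C-9a edge belongs to the six-membered ring, and C-3 holds the side lactone. Its five atoms are therefore one amine nitrogen, one acyl carbon (C-3), one aldehyde carbon (C-9a) and one alkyne (C-1≡C-2).
4. Forward order: the butenolide and the side lactone are present from the start. A four-component reaction joins the fragments, one acid-triggered cycloaddition closes the pyrrole and the carbocycle together, metathesis closes the azepine, and hydrogenation turns the butenolide into the cis-fused lactone.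
5. Stereochemistry: C-10 and C-11 come from an iminium-catalysed Mukaiyama–Michael addition, and C-9 from a catalyst-controlled SOMO allylation. C-18 comes from the chiral pool and C-20 from anti-methylation of a lactone enolate. C-12 and C-13 come from syn hydrogenation on the butenolide face that carries H-11.

Key step: step 13

Assumption: 1-isocyanocyclohexene is taken as a catalogue compound that is stored cold and used fresh, because it polymerises on standing.

**Route**

Step 1
Reactants: 1 3-methyltetronic acid
Product: 2 4-methyl-5-oxo-2,5-dihydrofuran-3-yl trifluoromethanesulfonate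
Conditions: Tf2O (1.1 equiv), iPr2NEt (1.2 equiv), CH2Cl2, −78 °C
Reagents that add atoms: trifluoromethanesulfonic anhydride, O=S(=O)(C(F)(F)F)OS(=O)(=O)C(F)(F)F
Why: Enol triflate formation, in which the amine deprotonates the vinylogous acid and Tf2O traps the enolate oxygen at low temperature, turning C-4 of the furanone into a cross-coupling electrophile.

Step 2
Reactants: 2 enol triflate; 3 trimethylsilylacetylene
Product: 4 3-methyl-4-[(trimethylsilyl)ethynyl]furan-2(5H)-one
Conditions: PdCl2(PPh3)2 (3 mol %), CuI (6 mol %), Et3N (2 equiv), THF, 23 °C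
Reagents that add atoms: none
Why: Sonogashira coupling, in which the electron-poor β-triflyloxy butenolide adds readily to zerovalent palladium and the copper acetylide of 3 transfers the alkyne at room temperature, the silyl cap excluding a second coupling.

Step 3
Reactants: 4 alkynyl butenolide
Product: 5 triisopropyl({3-methyl-4-[(trimethylsilyl)ethynyl]furan-2-yl}oxy)silane
Conditions: TIPSOTf (1.1 equiv), Et3N (1.5 equiv), CH2Cl2, 0 °C
Reagents that add atoms: triisopropylsilyl trifluoromethanesulfonate, CC(C)[Si](C(C)C)(C(C)C)OS(=O)(=O)C(F)(F)F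
Why: Soft enolisation to a silyl dienol ether, in which O-silylation of the lactone carbonyl makes the γ-CH2 acidic enough for Et3N and aromatisation to the 2-silyloxyfuran drives the reaction.

Step 4
Reactants: 5 silyloxyfuran; 6 (E)-pent-2-enal
Product: 7 (3R)-3-{(2R)-4-methyl-5-oxo-3-[(trimethylsilyl)ethynyl]-2,5-dihydrofuran-2-yl}pentanal (C-10 R, C-11 R; anti adduct with ethyl and lactone oxygen on opposite sides of the extended C-9–C-10–C-11–C-12 chain)
Conditions: (2S,5S)-5-benzyl-2-tert-butyl-3-methylimidazolidin-4-one·TfOH (20 mol %), 6 (3 equiv), H2O (2 equiv), CHCl3, −40 °C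
Reagents that add atoms: none
Why: Iminium-catalysed vinylogous Mukaiyama–Michael addition, in which the benzyl group of the (2S,5S)-catalyst covers one face of the (E)-iminium ion so that furan C-5 bonds to the open Re face of the β-carbon (C-10 = R), while the anti C-10/C-11 relationship is sought with the strong-acid/chlorinated-solvent variant known to reverse the usual syn course and is helped by the rod-like silylethynyl group, which in the syn arrangement would have to lie under the iminium nitrogen and the catalyst ring.

Step 5
Reactants: 7 butenolide aldehyde; 8 allyltrimethylsilane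
Product: 9 (2R,3R)-2-allyl-3-{(2R)-4-methyl-5-oxo-3-[(trimethylsilyl)ethynyl]-2,5-dihydrofuran-2-yl}pentanal (C-9 R)
Conditions: (2R,5R)-5-benzyl-2-tert-butyl-3-methylimidazolidin-4-one·TFA (20 mol %), 8 (2.5 equiv), (NH4)2Ce(NO3)6 (2 equiv), NaHCO3 (2 equiv), DME, −20 °C
Reagents that add atoms: none
Why: SOMO-activated α-allylation, in which tetravalent cerium oxidises the (E)-enamine to a 3π-electron radical cation, the allylsilane adds to the face left open by the benzyl group of the (2R,5R)-catalyst (C-9 = R under catalyst control, β-branched aldehydes being within the known scope), a second oxidation with loss of silicon gives the alkene, and the electron-poor enyne is polarity-mismatched with the electrophilic radical.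

Step 6
Reactants: 10 (R)-5-oxotetrahydrofuran-2-carboxylic acid
Product: 11 (R)-5-(hydroxymethyl)dihydrofuran-2(3H)-one
Conditions: BH3·SMe2 (1.1 equiv), THF, 0 → 23 °C; MeOH quench
Reagents that add atoms: none
Why: Chemoselective borane reduction, in which the free acid reacts through an acyloxyborane far faster than the lactone and the stereocentre is not touched.

Step 7
Reactants: 11 hydroxymethyl lactone
Product: 12 (R)-5-{[(tert-butyldiphenylsilyl)oxy]methyl}dihydrofuran-2(3H)-one
Conditions: TBDPSCl (1.1 equiv), imidazole (1.1 equiv), DMF, 23 °C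
Reagents that add atoms: tert-butyldiphenylsilyl chloride, CC(C)(C)[Si](Cl)(c1ccccc1)c1ccccc1
Why: Imidazole-assisted silylation of a primary alcohol, which installs the bulky group that later shields one face of the lactone enolate.

Step 8
Reactants: 12 silyl ether lactone
Product: 14 (3S,5R)-5-{[(tert-butyldiphenylsilyl)oxy]methyl}-3-methyldihydrofuran-2(3H)-one (3,5-trans), via lithium enolate 13 (not isolated)
Conditions: LDA (1.05 equiv), THF, −78 °C; MeI (3 equiv), −78 °C
Reagents that add atoms: iodomethane, CI
Why: Diastereoselective lactone enolate alkylation, in which MeI approaches the planar enolate 13 anti to the C-5 silyloxymethyl group, giving the trans lactone and setting the future C-20 as S.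

Step 9
Reactants: 14 trans-methyl lactone
Product: 15 (3S,5R)-5-(hydroxymethyl)-3-methyldihydrofuran-2(3H)-one
Conditions: HF·pyridine, THF, 0 → 23 °C
Reagents that add atoms: none
Why: Fluoride-mediated silyl ether cleavage in a non-basic medium, so that the α-methyl centre does not epimerise and the lactone does not migrate to the primary alcohol.

Step 10
Reactants: 15 hydroxymethyl methyl lactone
Product: 17 (2R,4S)-4-methyl-5-oxotetrahydrofuran-2-carboxylic acid, via aldehyde 16 (not isolated)
Conditions: TEMPO (20 mol %), PhI(OAc)2 (2.2 equiv), MeCN/H2O 1:1, 23 °C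
Reagents that add atoms: water, O
Why: Oxoammonium (TEMPO/PhI(OAc)2) oxidation of the primary alcohol through aldehyde 16 and its hydrate to the acid, in a nearly neutral medium that preserves both stereocentres.

Step 11
Reactants: 9 α-allyl aldehyde; 17 lactone acid; 18 allylamine; 19 1-isocyanocyclohexene
Product: 21 (3R,4R)-3-allyl-2-{allyl[(2R,4S)-4-methyl-5-oxotetrahydrofuran-2-carbonyl]amino}-N-(cyclohex-1-en-1-yl)-4-{(2R)-4-methyl-5-oxo-3-[(trimethylsilyl)ethynyl]-2,5-dihydrofuran-2-yl}hexanamide (both C-2 epimers), via allyl imine 20 (not isolated)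
Conditions: 18 (1.0 equiv), 4 Å MS, MeOH, 0 °C; then 17 and 19 (1.1 equiv each), 0 → 23 °C
Reagents that add atoms: none
Why: Ugi four-component reaction, in which acid 17 protonates imine 20, isocyanide 19 adds to the iminium carbon, the carboxylate adds to the nitrilium ion and the Mumm O→N acyl shift gives the bis-amide; the new centre (future C-9a) is a mixture that step 13 erases, and one equivalent of amine, the silyl cap on the enyne and the short imine lifetime limit conjugate addition and epimerisation at C-9.

Step 12
Reactants: 21 Ugi adduct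
Product: 22 (3R,4R)-3-allyl-2-{allyl[(2R,4S)-4-methyl-5-oxotetrahydrofuran-2-carbonyl]amino}-N-(cyclohex-1-en-1-yl)-4-[(2R)-3-ethynyl-4-methyl-5-oxo-2,5-dihydrofuran-2-yl]hexanamide (both C-2 epimers)
Conditions: AgNO3 (10 mol %), acetone/H2O, 23 °C
Reagents that add atoms: none
Why: Silver-catalysed protiodesilylation of an alkynylsilane, in which a silver acetylide forms at the C(sp)–Si bond and is protonated by water, the neutral medium sparing the acid-labile enamide, both lactones and the acidic H-11.

Step 13
Reactants: 22 terminal enyne Ugi adduct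
Product: 25 N-4,C-9-diallyl pyrrole tricycle (9R,10R,11R,18R,20S) carrying the fused butenolide and the side lactone, via münchnone 23 (not isolated), via bridged cycloadduct 24 (not isolated)
Conditions: HCl (4 M in dioxane, 1.5 equiv), dry toluene (0.005 M), 23 → 90 °C
Reagents that add atoms: none
Why: Protonation of the cyclohexenyl enamide at its β-carbon makes the secondary amide an acylating agent, the oxygen of the neighbouring tertiary amide closes on that carbonyl (5-exo-trig) and cyclohexanimine leaves as its hydrochloride, which gives the mesoionic 1,3-oxazolium-5-olate 23 with the side lactone on its C-2 (future C-3) and the tether on its C-4 (future C-9a). The closest known chemistry is the Huisgen münchnone–alkyne [3+2] cycloaddition with loss of CO2, both in its intramolecular form and in the form fed by acid from Ugi adducts of 1-isocyanocyclohexene. The azomethine-ylide part of 23 adds suprafacially and in concert across C-1≡C-2: the C-9a–C-1 bond closes the six-membered carbocycle (C-1, C-9a, C-9, C-10, C-11, C-12) over the four-atom tether, the C-3–C-2 bond closes the five-membered N-4/C-3/C-2/C-1/C-9a ring, and the bridged adduct 24 expels CO2 by retro-[4+2] to become the aromatic pyrrole. No lasting stereocentre is created, because C-9a of 22 and both bridgeheads of 24 end up sp2, so the epimer mixture converges while C-9, C-10, C-11, C-18 and C-20 are only carried along. The step needs regio- and site-selectivity: the tether allows only the internal alkyne carbon to reach C-9a, the butenolide-conjugated alkyne is the one electron-poor π-bond matched to the electron-rich dipole, and neither allyl group is long enough to span the dipole. High dilution and dry, base-free acid keep dimerisation, hydrolysis and deprotonation at C-18 in check, and the electron-withdrawing butenolide on the new pyrrole tempers acid ionisation of the C-18–O bond.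

Step 14
Reactants: 25 diallyl pyrrole tricycle
Product: 26 6,7-didehydro tetracycle with the azepine closed and the butenolide retained (9R,10R,11R,18R,20S)
Conditions: second-generation Grubbs catalyst (H2IMes)(PCy3)Cl2Ru=CHPh (5 mol %), CH2Cl2 (0.002 M), 40 °C
Reagents that add atoms: none
Why: Ring-closing metathesis of two monosubstituted alkenes to a seven-membered ring, favoured because the allyl groups sit on N-4 and on C-9 next to C-9a of the rigid pyrrole, the pyrrole nitrogen is not basic, and the tetrasubstituted butenolide alkene is inert to the carbene.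

Step 15
Reactants: 26 didehydro tetracycle
Product: 28 target CNP0232452.1 (9R,10R,11R,12S,13S,18R,20S), via azepane butenolide 27 (not isolated)
Conditions: H2 (50 bar), 5% Rh/Al2O3, EtOAc, 23 °C
Reagents that add atoms: none
Why: Heterogeneous syn hydrogenation, in which the disubstituted C-6=C-7 bond is saturated first (27) and the tetrasubstituted C-12=C-13 bond then takes both hydrogens on the butenolide face that carries H-11, the other face being blocked by C-10 and its ethyl group, which gives the cis ring fusion (C-12 = S) and the all-cis H-11/H-12/H-13 lactone (C-13 = S); rhodium is chosen over palladium for its low tendency to cleave the C-18–O bond next to the pyrrole.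

**Compound list**

1 | 3-methyltetronic acid (4-hydroxy-3-methylfuran-2(5H)-one) | CC1=C(O)COC1=O | starting material
2 | 4-methyl-5-oxo-2,5-dihydrofuran-3-yl trifluoromethanesulfonate | CC1=C(OS(=O)(=O)C(F)(F)F)COC1=O | intermediate
3 | trimethylsilylacetylene | C[Si](C)(C)C#C | starting material
4 | 3-methyl-4-[(trimethylsilyl)ethynyl]furan-2(5H)-one | CC1=C(C#C[Si](C)(C)C)COC1=O | intermediate
5 | triisopropyl({3-methyl-4-[(trimethylsilyl)ethynyl]furan-2-yl}oxy)silane | CC1=C(O[Si](C(C)C)(C(C)C)C(C)C)OC=C1C#C[Si](C)(C)C | intermediate
6 | (E)-pent-2-enal | CC/C=C/C=O | starting material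
7 | (3R)-3-{(2R)-4-methyl-5-oxo-3-[(trimethylsilyl)ethynyl]-2,5-dihydrofuran-2-yl}pentanal | CC[C@H](CC=O)[C@H]1OC(=O)C(C)=C1C#C[Si](C)(C)C | intermediate
8 | allyltrimethylsilane | C=CC[Si](C)(C)C | starting material
9 | (2R,3R)-2-allyl-3-{(2R)-4-methyl-5-oxo-3-[(trimethylsilyl)ethynyl]-2,5-dihydrofuran-2-yl}pentanal | CC[C@H]([C@@H](CC=C)C=O)[C@H]1OC(=O)C(C)=C1C#C[Si](C)(C)C | intermediate
10 | (R)-5-oxotetrahydrofuran-2-carboxylic acid | OC(=O)[C@H]1CCC(=O)O1 | starting material
11 | (R)-5-(hydroxymethyl)dihydrofuran-2(3H)-one | OC[C@H]1CCC(=O)O1 | intermediate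
12 | (R)-5-{[(tert-butyldiphenylsilyl)oxy]methyl}dihydrofuran-2(3H)-one | CC(C)(C)[Si](c1ccccc1)(c1ccccc1)OC[C@H]1CCC(=O)O1 | intermediate
13 | lithium enolate of 12 (not isolated) | [Li+].[O-]C1=CC[C@H](CO[Si](c2ccccc2)(c2ccccc2)C(C)(C)C)O1 | intermediate
14 | (3S,5R)-5-{[(tert-butyldiphenylsilyl)oxy]methyl}-3-methyldihydrofuran-2(3H)-one | CC(C)(C)[Si](c1ccccc1)(c1ccccc1)OC[C@H]1C[C@H](C)C(=O)O1 | intermediate
15 | (3S,5R)-5-(hydroxymethyl)-3-methyldihydrofuran-2(3H)-one | OC[C@H]1C[C@H](C)C(=O)O1 | intermediate
16 | (2R,4S)-4-methyl-5-oxotetrahydrofuran-2-carbaldehyde (not isolated) | O=C[C@H]1C[C@H](C)C(=O)O1 | intermediate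
17 | (2R,4S)-4-methyl-5-oxotetrahydrofuran-2-carboxylic acid | OC(=O)[C@H]1C[C@H](C)C(=O)O1 | intermediate
18 | allylamine | C=CCN | starting material
19 | 1-isocyanocyclohexene | [C-]#[N+]C1=CCCCC1 | starting material
20 | (E)-N-allyl imine of aldehyde 9 (not isolated) | CC[C@H]([C@@H](CC=C)/C=N/CC=C)[C@H]1OC(=O)C(C)=C1C#C[Si](C)(C)C | intermediate
21 | Ugi bis-amide with silylated enyne, mixture at the future C-9a | CC[C@H]([C@@H](CC=C)C(N(CC=C)C(=O)[C@H]3C[C@H](C)C(=O)O3)C(=O)NC4=CCCCC4)[C@H]2OC(=O)C(C)=C2C#C[Si](C)(C)C | intermediate
22 | Ugi bis-amide with free terminal enyne, mixture at the future C-9a | CC[C@H]([C@@H](CC=C)C(N(CC=C)C(=O)[C@H]3C[C@H](C)C(=O)O3)C(=O)NC4=CCCCC4)[C@H]2OC(=O)C(C)=C2C#C | intermediate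
23 | münchnone: 3-allyl-1,3-oxazolium-5-olate with the side lactone on C-2 and the enyne tether on C-4 (not isolated) | CC[C@H]([C@@H](CC=C)C1=C([O-])OC([C@H]2C[C@H](C)C(=O)O2)=[N+]1CC=C)[C@H]3OC(=O)C(C)=C3C#C | intermediate
24 | bridged 2-oxa-7-azabicyclo[2.2.1]hept-5-en-3-one cycloadduct, bridgeheads undefined (not isolated) | CC[C@H]1[C@H]2OC(=O)C(C)=C2C2=CC3([C@H]4C[C@H](C)C(=O)O4)OC(=O)C2(N3CC=C)[C@@H]1CC=C | intermediate
25 | N-4,C-9-diallyl pyrrole tricycle: tetrahydroindole with the α-methylbutenolide fused at C-11/C-12, ethyl on C-10 and the side lactone on C-3 (9R,10R,11R,18R,20S) | CC[C@H]1[C@H]2OC(=O)C(C)=C2c2cc([C@H]3C[C@H](C)C(=O)O3)n(CC=C)c2[C@@H]1CC=C | intermediate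
26 | 6,7-didehydro tetracycle with a (Z)-alkene in the azepine and the butenolide retained | CC[C@H]1[C@H]2OC(=O)C(C)=C2c2cc([C@H]3C[C@H](C)C(=O)O3)n3c2[C@@H]1CC=CC3 | intermediate
27 | azepane butenolide, the 12,13-didehydro target (not isolated) | CC[C@H]1[C@H]2OC(=O)C(C)=C2c2cc([C@H]3C[C@H](C)C(=O)O3)n3c2[C@@H]1CCCC3 | intermediate
28 | CNP0232452.1 (9R,10R,11R,12S,13S,18R,20S) | CC[C@H]1[C@H]2OC(=O)[C@@H](C)[C@H]2c2cc([C@H]3C[C@H](C)C(=O)O3)n3c2[C@@H]1CCCC3 | target

**Step count**

The route has 15 steps in total. The longest linear sequence is 10 steps (steps 1–5 followed by 11–15). The acid branch, steps 6–10 followed by 11–15, is equally long.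

**Steps most likely to fail**

Step 4 is the weakest point stereochemically. Simple alkyl enals tend to give the syn adduct in this iminium-catalysed addition, so the anti selectivity may be poor or the sense at C-11 may stay reversed. The strong-acid salt may also protodesilylate furan 5 back to 4. The fallback replaces iminium catalysis with chelating Lewis-acid catalysis, where silyloxyfurans are known to add anti to N-enoyl oxazolidinones.

- The fallback sets out from 5.
- Furan 5 is added to 3-[(E)-pent-2-enoyl]-1,3-oxazolidin-2-one F1, made from (E)-pent-2-enoyl chloride and lithiated oxazolidin-2-one. The catalyst is Cu(OTf)2 with a C2-symmetric tert-butyl-bis(oxazoline) ligand (antipode chosen for 10R) in CH2Cl2, followed by aqueous work-up. This gives the anti imide adduct F2.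
- NaBH4 in THF/H2O reduces the exocyclic imide carbonyl to the primary alcohol F3.
- Dess–Martin periodinane oxidises it to aldehyde 7, where the route is rejoined.

Step 13 may fail in several ways: hydrolysis or dimerisation of the dipole, slow cycloaddition if the tether folds the linear enyne badly under the dipole, addition of HCl to the enyne, or acid-induced loss of configuration at C-18. The fallback separates dipole generation from the acid.

- The fallback sets out from 22.
- Dilute aqueous HCl in THF converts 22 into the N-acyl-N-allyl amino acid F4. This is the known hydrolysis of the cyclohexenyl amide by way of the same oxazolium ion.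
- Cyclodehydration with N,N'-diisopropylcarbodiimide in dilute toluene at 60–80 °C, the classical neutral entry to münchnones, regenerates 23.
- Münchnone 23 cyclises through 24 and loses CO2 to give 25, where the route is rejoined.

Step 15 may stall at 27, because the tetrasubstituted alkene is a push–pull system conjugated to the pyrrole. It may also overrun, through saturation of the pyrrole ring or hydrogenolysis of the C-18–O bond. Facial selectivity is the smaller concern. The fallback replaces surface hydrogenation with two chemically distinct reductions.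

- The fallback sets out from 26.
- Diimide (2-nitrobenzenesulfonyl hydrazide, Et3N, CH2Cl2, 23 °C) reduces the C-6=C-7 bond alone, so that 27 is isolated.
- Nickel boride (NiCl2·6H2O, NaBH4, MeOH/THF, −30 °C) then reduces the butenolide by conjugate hydride delivery. Hydride should arrive at C-12 and the proton at C-13, both from the H-11 face, at a temperature too low for base epimerisation of the kinetically set C-13.
- This returns to the route at 28 and makes no compound outside the list (F0).

**Further compounds**

F1 | step 4 | 3-[(E)-pent-2-enoyl]-1,3-oxazolidin-2-one | CC/C=C/C(=O)N1CCOC1=O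
F2 | step 4 | 3-[(3R)-3-{(2R)-4-methyl-5-oxo-3-[(trimethylsilyl)ethynyl]-2,5-dihydrofuran-2-yl}pentanoyl]-1,3-oxazolidin-2-one | CC[C@H](CC(=O)N1CCOC1=O)[C@H]2OC(=O)C(C)=C2C#C[Si](C)(C)C
F3 | step 4 | (5R)-5-[(3R)-1-hydroxypentan-3-yl]-3-methyl-4-[(trimethylsilyl)ethynyl]furan-2(5H)-one | CC[C@H](CCO)[C@H]1OC(=O)C(C)=C1C#C[Si](C)(C)C
F4 | step 13 | (3R,4R)-3-allyl-2-{allyl[(2R,4S)-4-methyl-5-oxotetrahydrofuran-2-carbonyl]amino}-4-[(2R)-3-ethynyl-4-methyl-5-oxo-2,5-dihydrofuran-2-yl]hexanoic acid (both C-2 epimers) | CC[C@H]([C@@H](CC=C)C(N(CC=C)C(=O)[C@H]1C[C@H](C)C(=O)O1)C(=O)O)[C@H]2OC(=O)C(C)=C2C#C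
F0 | step 15 | none | none
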